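**Plan**

1. Numbering is that of isochromene (O2, C1, C3, C4, C4a, C5–C8, C8a; primes for the 6-hydroxy half). Ring A is the pyran, ring B the carbocycle, TBSO is tert-butyldimethylsilyloxy.
2. Cuts, in retrosynthetic order: (a) the four aryl silyl ethers; (b) the exocyclic C5=CH bond of the linker (Knoevenagel between the C5 methylene of 6,8-dione 19 and dienal 20), so both halves come from one bicyclic diol 17; (c) the C4–C4a bond of ring A; (d) O2–C3 (enol ether); (e) C8a–C1; (f) C7–O (orsellinate).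
3. The feature that allows cut (c): C4a is the β-carbon of the C8 enone of ring B, and C4 is the terminal carbon of a 2-alkoxy-1,3-diene held on C8a through C1–O2. A dehydrogenative 6-endo palladium coupling of these two C–H carbons closes ring A and gives the whole O2–C3=C4–C4a=C8a–C8=O chromophore with the side chain in place.
4. Forward: the orsellinate is put on C7 of achiral 2-methylcyclohexane-1,3-dione; ring B is desymmetrized, dehydrogenated and hydroxymethylated; the dienyl ether is attached and ring A is closed; the halves then diverge (acetate and C6 ketone on the left, dienal on the right), are joined at C5 and desilylated.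
5. Stereochemistry: C6 and C7 arise together in the catalyst-controlled transfer hydrogenation of the mirror-symmetric dione 6 and supply C7, C7′ and C6′ of the target; C7 is quaternary and cannot epimerize.
6. Alkene geometry: both (E)-alkenes come from (E)-pent-2-en-4-yn-1-ol; the (Z)-C5 alkylidene comes from thermodynamic control in the condensation.

Key step: step 10

Remark: the (R,R)-ligand in step 3 is assumed to deliver the (6R)-alcohol; if the sense of induction is opposite, the (S,S)-ligand is used.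

Step 1
Reactants: 1 orsellinic acid (2,4-dihydroxy-6-methylbenzoic acid)
Product: 3 2,4-bis(TBSO)-6-methylbenzoic acid, via tert-butyldimethylsilyl 2,4-bis(TBSO)-6-methylbenzoate 2 (not isolated)
Conditions: TBSCl, imidazole, DMF, 23 °C; then AcOH–THF–H2O, 23 °C
Reagents that add atoms: tert-butyldimethylsilyl chloride, CC(C)(C)[Si](C)(C)Cl
Why: Exhaustive silylation followed by selective hydrolysis of the much more labile silyl ester should leave the two aryl silyl ethers and the free acid (standard silyl protection).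

Step 2
Reactants: 3 2,4-bis(TBSO)-6-methylbenzoic acid; 4 2-methylcyclohexane-1,3-dione
Product: 6 2-methyl-1,3-dioxocyclohexan-2-yl 2,4-bis(TBSO)-6-methylbenzoate, via bis(aroyloxy)iodobenzene 5 (not isolated)
Conditions: PhI(OAc)2 (1.0 equiv), 3 (2.2 equiv), PhCl, 50 °C, 20 mbar; then 4, CH2Cl2, 23 °C
Reagents that add atoms: none
Why: Ligand exchange on trivalent iodine gives 5, and its reaction with the enol of the 2-substituted 1,3-diketone followed by reductive ligand coupling (hypervalent-iodine α-acyloxylation of β-dicarbonyls) should form the tertiary C7–O bond without exposing a free α-ketol; the product has a mirror plane, so no stereocenter is set yet.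

Step 3
Reactants: 6 2-methyl-1,3-dioxocyclohexan-2-yl 2,4-bis(TBSO)-6-methylbenzoate
Product: 7 (1R,2R)-2-hydroxy-1-methyl-6-oxocyclohexyl 2,4-bis(TBSO)-6-methylbenzoate
Conditions: RuCl[(R,R)-TsDPEN](p-cymene) (2 mol %), HCO2H–Et3N (5:2), CH2Cl2, 23 °C
Reagents that add atoms: none
Why: Noyori-type asymmetric transfer hydrogenation desymmetrizes the 2,2-disubstituted 1,3-dione, the catalyst selecting one enantiotopic carbonyl and hydride entering anti to the axial aroyloxy group, so that C6 (R, OH cis to the ester) and the quaternary C7 (R) are fixed in the same event.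

Step 4
Reactants: 7 (1R,2R)-2-hydroxy-1-methyl-6-oxocyclohexyl 2,4-bis(TBSO)-6-methylbenzoate
Product: 8 (1R,2R)-1-methyl-6-oxo-2-(triethylsilyloxy)cyclohexyl 2,4-bis(TBSO)-6-methylbenzoate
Conditions: TESOTf, 2,6-lutidine, CH2Cl2, −78 °C
Reagents that add atoms: triethylsilyl trifluoromethanesulfonate, CC[Si](CC)(CC)OS(=O)(=O)C(F)(F)F
Why: Silyl triflate protection of the hindered secondary alcohol masks C6–OH for the enolization and coupling steps, and the group can later be removed by acid without touching the aryl silyl ethers.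

Step 5
Reactants: 8 (1R,2R)-1-methyl-6-oxo-2-(triethylsilyloxy)cyclohexyl 2,4-bis(TBSO)-6-methylbenzoate
Product: 10 (1R,6R)-1-methyl-2-oxo-6-(triethylsilyloxy)cyclohex-3-en-1-yl 2,4-bis(TBSO)-6-methylbenzoate, via trimethylsilyl enol ether 9 (not isolated)
Conditions: TMSOTf, Et3N, CH2Cl2, 0 °C; then Pd(OAc)2 (1.05 equiv), MeCN, 23 °C
Reagents that add atoms: none
Why: Soft enolization can only go toward C8a because C7 is quaternary, and Saegusa–Ito oxidation of silyl enol ether 9 should give the C8a=C4a enone.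

Step 6
Reactants: 10 (1R,6R)-1-methyl-2-oxo-6-(triethylsilyloxy)cyclohex-3-en-1-yl 2,4-bis(TBSO)-6-methylbenzoate
Product: 11 (1R,6R)-3-(hydroxymethyl)-1-methyl-2-oxo-6-(triethylsilyloxy)cyclohex-3-en-1-yl 2,4-bis(TBSO)-6-methylbenzoate
Conditions: aq. CH2O (37 %), DMAP (0.2 equiv), THF–H2O (4:1), 23 °C
Reagents that add atoms: formaldehyde, C=O
Why: Morita–Baylis–Hillman reaction with formaldehyde (DMAP adds to C4a, the enolate is hydroxymethylated at C8a, DMAP leaves) should install C1 as the α-hydroxymethyl group of the enone.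

Step 7
Reactants: 12 (E)-pent-2-en-4-yn-1-ol
Product: 13 (E)-tert-butyldimethyl(pent-2-en-4-yn-1-yloxy)silane
Conditions: TBSCl, imidazole, CH2Cl2, 0 °C
Reagents that add atoms: tert-butyldimethylsilyl chloride, CC(C)(C)[Si](C)(C)Cl
Why: Standard silylation protects the primary allylic alcohol for the copper and palladium steps.

Step 8
Reactants: 13 (E)-tert-butyldimethyl(pent-2-en-4-yn-1-yloxy)silane
Product: 14 (E)-tert-butyldimethyl{[4-(4,4,5,5-tetramethyl-1,3,2-dioxaborolan-2-yl)penta-2,4-dien-1-yl]oxy}silane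
Conditions: B2pin2, CuCl (5 mol %), SIMes·HCl (5 mol %), NaOt-Bu (10 mol %), MeOH (2 equiv), THF, 0 °C
Reagents that add atoms: bis(pinacolato)diboron, CC1(C)OB(OC1(C)C)B1OC(C)(C)C(C)(C)O1
Why: Copper-catalyzed protoboration of the terminal alkyne (syn borylcupration, then protonation by methanol) with an N-aryl carbene ligand and a conjugating alkenyl substituent should place boron on the internal carbon and leave the (E)-alkene untouched.

Step 9
Reactants: 11 (1R,6R)-3-(hydroxymethyl)-1-methyl-2-oxo-6-(triethylsilyloxy)cyclohex-3-en-1-yl 2,4-bis(TBSO)-6-methylbenzoate; 14 (E)-tert-butyldimethyl{[4-(4,4,5,5-tetramethyl-1,3,2-dioxaborolan-2-yl)penta-2,4-dien-1-yl]oxy}silane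
Product: 15 (1R,6R)-1-methyl-2-oxo-3-({[(3E)-5-(TBSO)penta-1,3-dien-2-yl]oxy}methyl)-6-(triethylsilyloxy)cyclohex-3-en-1-yl 2,4-bis(TBSO)-6-methylbenzoate
Conditions: 14 (2 equiv), Cu(OAc)2 (2 equiv), Et3N (4 equiv), 4 Å MS, CH2Cl2, 23 °C
Reagents that add atoms: none
Why: Chan–Lam-type oxidative C–O coupling of an alkenylboronate with a primary alcohol (transmetalation to copper, then C–O reductive elimination) should form the O2–C3 enol ether bond at room temperature under nearly neutral conditions that spare the enone and do not trigger Claisen rearrangement of the allyl vinyl ether.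

Step 10
Reactants: 15 (1R,6R)-1-methyl-2-oxo-3-({[(3E)-5-(TBSO)penta-1,3-dien-2-yl]oxy}methyl)-6-(triethylsilyloxy)cyclohex-3-en-1-yl 2,4-bis(TBSO)-6-methylbenzoate
Product: 16 (6R,7R)-3-[(E)-3-(TBSO)prop-1-enyl]-7-methyl-8-oxo-6-(triethylsilyloxy)-5,6,7,8-tetrahydro-1H-isochromen-7-yl 2,4-bis(TBSO)-6-methylbenzoate
Conditions: Pd(OAc)2 (0.2 equiv), NaOAc, 4 Å MS, O2 (1 atm), DMSO, 45 °C
Reagents that add atoms: none
Why: Proposed new method: divalent palladium should attack the terminal carbon C4 of the electron-rich 2-alkoxydiene (the cation is an oxocarbenium ion at C3 that is also allylic), acetate removes the C4 proton, and the resulting 2-alkoxyalkenylpalladium, whose geometry can equilibrate through the oxocarbenium form, inserts the tethered enone with C4 adding to the β-carbon C4a; the C8a palladium enolate then equilibrates through its O-bound form, loses H-4a by syn β-hydride elimination to restore the C4a=C8a enone, and zerovalent palladium is reoxidized by O2. The closest known reaction types are the Pd(OAc)2-mediated cycloalkenylation of silyl enol ethers onto tethered alkenes (Saegusa–Ito type) and the dehydrogenative Heck (Fujiwara–Moritani) coupling of cyclic enol ethers with acrylates. Ring A closes in the 6-endo-trig mode with both enone carbons inside the new ring; the alternative 5-exo attack at C8a would put palladium on the unstabilized β-carbon and runs against the polarization of the enone. No stereocenter is created, and C6 and C7 are not touched. The step needs β-hydride elimination to win over β-alkoxide elimination at the C8a–Pd stage, which the new six-membered ring should secure because the C1–O2 bond cannot become syn-coplanar with the exocyclic C8a–Pd bond. It also needs the enol ether to survive, for which acetate buffer, sieves and the absence of protic acid are chosen, and the product, a push-pull dienyl ether, should be too electron-poor to react again.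

Step 11
Reactants: 16 (6R,7R)-3-[(E)-3-(TBSO)prop-1-enyl]-7-methyl-8-oxo-6-(triethylsilyloxy)-5,6,7,8-tetrahydro-1H-isochromen-7-yl 2,4-bis(TBSO)-6-methylbenzoate
Product: 17 (6R,7R)-6-hydroxy-3-[(E)-3-hydroxyprop-1-enyl]-7-methyl-8-oxo-5,6,7,8-tetrahydro-1H-isochromen-7-yl 2,4-bis(TBSO)-6-methylbenzoate
Conditions: CSA (0.2 equiv), MeOH–CH2Cl2 (1:1), 0 °C
Reagents that add atoms: none
Why: Acid-catalyzed methanolysis of alkyl silyl ethers should remove the TES and the primary TBS group, while the aryl silyl ethers, which are far more stable to acid, and the push-pull dienyl ether stay intact.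

Step 12
Reactants: 17 (6R,7R)-6-hydroxy-3-[(E)-3-hydroxyprop-1-enyl]-7-methyl-8-oxo-5,6,7,8-tetrahydro-1H-isochromen-7-yl 2,4-bis(TBSO)-6-methylbenzoate
Product: 18 (6R,7R)-3-[(E)-3-acetoxyprop-1-enyl]-6-hydroxy-7-methyl-8-oxo-5,6,7,8-tetrahydro-1H-isochromen-7-yl 2,4-bis(TBSO)-6-methylbenzoate
Conditions: Ac2O (1.1 equiv), pyridine, CH2Cl2, −20 °C
Reagents that add atoms: acetic anhydride, CC(=O)OC(C)=O
Why: Acetylation with a slight excess of anhydride at low temperature should be selective for the unhindered primary allylic alcohol over the secondary C6–OH flanked by the quaternary C7.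

Step 13
Reactants: 18 (6R,7R)-3-[(E)-3-acetoxyprop-1-enyl]-6-hydroxy-7-methyl-8-oxo-5,6,7,8-tetrahydro-1H-isochromen-7-yl 2,4-bis(TBSO)-6-methylbenzoate
Product: 19 (7R)-3-[(E)-3-acetoxyprop-1-enyl]-7-methyl-6,8-dioxo-5,6,7,8-tetrahydro-1H-isochromen-7-yl 2,4-bis(TBSO)-6-methylbenzoate
Conditions: Dess–Martin periodinane, CH2Cl2, 0 °C
Reagents that add atoms: none
Why: Dess–Martin oxidation of the secondary alcohol gives the C6 ketone and with it the vinylogous 1,3-diketone whose C5 methylene is activated; C7 is quaternary and cannot epimerize.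

Step 14
Reactants: 17 (6R,7R)-6-hydroxy-3-[(E)-3-hydroxyprop-1-enyl]-7-methyl-8-oxo-5,6,7,8-tetrahydro-1H-isochromen-7-yl 2,4-bis(TBSO)-6-methylbenzoate
Product: 20 (6R,7R)-6-hydroxy-7-methyl-8-oxo-3-[(E)-3-oxoprop-1-enyl]-5,6,7,8-tetrahydro-1H-isochromen-7-yl 2,4-bis(TBSO)-6-methylbenzoate
Conditions: MnO2 (excess), CH2Cl2, 23 °C
Reagents that add atoms: none
Why: MnO2 oxidizes only the allylic (dienylic) primary alcohol to the dienal and should leave the saturated secondary C6′–OH alone (chemoselective allylic oxidation).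

Step 15
Reactants: 19 (7R)-3-[(E)-3-acetoxyprop-1-enyl]-7-methyl-6,8-dioxo-5,6,7,8-tetrahydro-1H-isochromen-7-yl 2,4-bis(TBSO)-6-methylbenzoate; 20 (6R,7R)-6-hydroxy-7-methyl-8-oxo-3-[(E)-3-oxoprop-1-enyl]-5,6,7,8-tetrahydro-1H-isochromen-7-yl 2,4-bis(TBSO)-6-methylbenzoate
Product: 21 tetrakis(tert-butyldimethylsilyl) ether of the target (all four phenols silylated)
Conditions: piperidine (0.1 equiv), AcOH (0.1 equiv), 4 Å MS, CH2Cl2, 23 °C
Reagents that add atoms: none
Why: Knoevenagel condensation: C5–H2 of 19 is α to the C6 ketone and vinylogous to the C8 ketone, the enal is activated as its iminium ion, and reversible addition–dehydration should settle on the (Z)-alkylidene in which the dienyl chain lies on the C6 carbonyl side away from H-4, the (E)-alkene of 20 being carried through.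

Step 16
Reactants: 21 tetrakis(tert-butyldimethylsilyl) ether of the target
Product: 22 target CNP0239166.2
Conditions: TBAF (4.4 equiv), AcOH (4.4 equiv), THF, 0 °C
Reagents that add atoms: none
Why: Buffered fluoride cleaves the four aryl silyl ethers (standard desilylation) under nearly neutral conditions that should spare the allylic acetate, the hindered tertiary esters and the alkylidene dione.

**Compound list**

1 | orsellinic acid (2,4-dihydroxy-6-methylbenzoic acid) | Cc1cc(O)cc(O)c1C(=O)O | starting material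
2 | tert-butyldimethylsilyl 2,4-bis(tert-butyldimethylsilyloxy)-6-methylbenzoate | Cc1cc(O[Si](C)(C)C(C)(C)C)cc(O[Si](C)(C)C(C)(C)C)c1C(=O)O[Si](C)(C)C(C)(C)C | intermediate
3 | 2,4-bis(tert-butyldimethylsilyloxy)-6-methylbenzoic acid | Cc1cc(O[Si](C)(C)C(C)(C)C)cc(O[Si](C)(C)C(C)(C)C)c1C(=O)O | intermediate
4 | 2-methylcyclohexane-1,3-dione | CC1C(=O)CCCC1=O | starting material
5 | bis[2,4-bis(tert-butyldimethylsilyloxy)-6-methylbenzoyloxy]iodobenzene | Cc1cc(O[Si](C)(C)C(C)(C)C)cc(O[Si](C)(C)C(C)(C)C)c1C(=O)OI(OC(=O)c1c(C)cc(O[Si](C)(C)C(C)(C)C)cc1O[Si](C)(C)C(C)(C)C)c1ccccc1 | intermediate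
6 | 2-methyl-1,3-dioxocyclohexan-2-yl 2,4-bis(tert-butyldimethylsilyloxy)-6-methylbenzoate | CC1(OC(=O)c2c(C)cc(O[Si](C)(C)C(C)(C)C)cc2O[Si](C)(C)C(C)(C)C)C(=O)CCCC1=O | intermediate
7 | (1R,2R)-2-hydroxy-1-methyl-6-oxocyclohexyl 2,4-bis(tert-butyldimethylsilyloxy)-6-methylbenzoate | O=C1[C@](C)(OC(=O)c3c(C)cc(O[Si](C)(C)C(C)(C)C)cc3O[Si](C)(C)C(C)(C)C)[C@H](O)CCC1 | intermediate
8 | (1R,2R)-1-methyl-6-oxo-2-(triethylsilyloxy)cyclohexyl 2,4-bis(tert-butyldimethylsilyloxy)-6-methylbenzoate | O=C1[C@](C)(OC(=O)c3c(C)cc(O[Si](C)(C)C(C)(C)C)cc3O[Si](C)(C)C(C)(C)C)[C@H](O[Si](CC)(CC)CC)CCC1 | intermediate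
9 | trimethylsilyl enol ether of 8 (C8–OSiMe3, C8=C8a) | C[Si](C)(C)OC=1[C@](C)(OC(=O)c3c(C)cc(O[Si](C)(C)C(C)(C)C)cc3O[Si](C)(C)C(C)(C)C)[C@H](O[Si](CC)(CC)CC)CCC=1 | intermediate
10 | (1R,6R)-1-methyl-2-oxo-6-(triethylsilyloxy)cyclohex-3-en-1-yl 2,4-bis(tert-butyldimethylsilyloxy)-6-methylbenzoate | O=C1[C@](C)(OC(=O)c3c(C)cc(O[Si](C)(C)C(C)(C)C)cc3O[Si](C)(C)C(C)(C)C)[C@H](O[Si](CC)(CC)CC)CC=C1 | intermediate
11 | (1R,6R)-3-(hydroxymethyl)-1-methyl-2-oxo-6-(triethylsilyloxy)cyclohex-3-en-1-yl 2,4-bis(tert-butyldimethylsilyloxy)-6-methylbenzoate | O=C1[C@](C)(OC(=O)c3c(C)cc(O[Si](C)(C)C(C)(C)C)cc3O[Si](C)(C)C(C)(C)C)[C@H](O[Si](CC)(CC)CC)CC=C1CO | intermediate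
12 | (E)-pent-2-en-4-yn-1-ol | C#C/C=C/CO | starting material
13 | (E)-tert-butyldimethyl(pent-2-en-4-yn-1-yloxy)silane | C#C/C=C/CO[Si](C)(C)C(C)(C)C | intermediate
14 | (E)-tert-butyldimethyl{[4-(4,4,5,5-tetramethyl-1,3,2-dioxaborolan-2-yl)penta-2,4-dien-1-yl]oxy}silane | C=C(B1OC(C)(C)C(C)(C)O1)/C=C/CO[Si](C)(C)C(C)(C)C | intermediate
15 | (1R,6R)-1-methyl-2-oxo-3-({[(3E)-5-(tert-butyldimethylsilyloxy)penta-1,3-dien-2-yl]oxy}methyl)-6-(triethylsilyloxy)cyclohex-3-en-1-yl 2,4-bis(tert-butyldimethylsilyloxy)-6-methylbenzoate | O=C1[C@](C)(OC(=O)c3c(C)cc(O[Si](C)(C)C(C)(C)C)cc3O[Si](C)(C)C(C)(C)C)[C@H](O[Si](CC)(CC)CC)CC=C1COC(=C)/C=C/CO[Si](C)(C)C(C)(C)C | intermediate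
16 | (6R,7R)-3-[(E)-3-(tert-butyldimethylsilyloxy)prop-1-enyl]-7-methyl-8-oxo-6-(triethylsilyloxy)-5,6,7,8-tetrahydro-1H-isochromen-7-yl 2,4-bis(tert-butyldimethylsilyloxy)-6-methylbenzoate | O=C1[C@](C)(OC(=O)c3c(C)cc(O[Si](C)(C)C(C)(C)C)cc3O[Si](C)(C)C(C)(C)C)[C@H](O[Si](CC)(CC)CC)CC2=C1COC(/C=C/CO[Si](C)(C)C(C)(C)C)=C2 | intermediate
17 | (6R,7R)-6-hydroxy-3-[(E)-3-hydroxyprop-1-enyl]-7-methyl-8-oxo-5,6,7,8-tetrahydro-1H-isochromen-7-yl 2,4-bis(tert-butyldimethylsilyloxy)-6-methylbenzoate | O=C1[C@](C)(OC(=O)c3c(C)cc(O[Si](C)(C)C(C)(C)C)cc3O[Si](C)(C)C(C)(C)C)[C@H](O)CC2=C1COC(/C=C/CO)=C2 | intermediate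
18 | (6R,7R)-3-[(E)-3-acetoxyprop-1-enyl]-6-hydroxy-7-methyl-8-oxo-5,6,7,8-tetrahydro-1H-isochromen-7-yl 2,4-bis(tert-butyldimethylsilyloxy)-6-methylbenzoate | O=C1[C@](C)(OC(=O)c3c(C)cc(O[Si](C)(C)C(C)(C)C)cc3O[Si](C)(C)C(C)(C)C)[C@H](O)CC2=C1COC(/C=C/COC(C)=O)=C2 | intermediate
19 | (7R)-3-[(E)-3-acetoxyprop-1-enyl]-7-methyl-6,8-dioxo-5,6,7,8-tetrahydro-1H-isochromen-7-yl 2,4-bis(tert-butyldimethylsilyloxy)-6-methylbenzoate | O=C1[C@](C)(OC(=O)c3c(C)cc(O[Si](C)(C)C(C)(C)C)cc3O[Si](C)(C)C(C)(C)C)C(=O)CC2=C1COC(/C=C/COC(C)=O)=C2 | intermediate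
20 | (6R,7R)-6-hydroxy-7-methyl-8-oxo-3-[(E)-3-oxoprop-1-enyl]-5,6,7,8-tetrahydro-1H-isochromen-7-yl 2,4-bis(tert-butyldimethylsilyloxy)-6-methylbenzoate | O=C1[C@](C)(OC(=O)c3c(C)cc(O[Si](C)(C)C(C)(C)C)cc3O[Si](C)(C)C(C)(C)C)[C@H](O)CC2=C1COC(/C=C/C=O)=C2 | intermediate
21 | tetrakis(tert-butyldimethylsilyl) ether of the target (all four phenols silylated; (5Z)-alkylidene, both chain alkenes E, 7R, 6′R, 7′R) | CC(=O)OC/C=C/C1=CC2=C(CO1)C(=O)[C@](C)(OC(=O)c1c(C)cc(O[Si](C)(C)C(C)(C)C)cc1O[Si](C)(C)C(C)(C)C)C(=O)/C2=C\C=C\C1=CC2=C(CO1)C(=O)[C@](C)(OC(=O)c1c(C)cc(O[Si](C)(C)C(C)(C)C)cc1O[Si](C)(C)C(C)(C)C)[C@H](O)C2 | intermediate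
22 | CNP0239166.2: (5Z,7R)-3-[(E)-3-acetoxyprop-1-enyl]-5-{(E)-3-[(6R,7R)-7-(2,4-dihydroxy-6-methylbenzoyloxy)-6-hydroxy-7-methyl-8-oxo-5,6,7,8-tetrahydro-1H-isochromen-3-yl]prop-2-enylidene}-7-methyl-6,8-dioxo-5,6,7,8-tetrahydro-1H-isochromen-7-yl 2,4-dihydroxy-6-methylbenzoate | CC(=O)OC/C=C/C1=CC2=C(CO1)C(=O)[C@](C)(OC(=O)c1c(C)cc(O)cc1O)C(=O)/C2=C\C=C\C1=CC2=C(CO1)C(=O)[C@](C)(OC(=O)c1c(C)cc(O)cc1O)[C@H](O)C2 | target

**Step count and risks**

Total step count: 16. Longest linear sequence: 13 steps (1, 2, 3, 4, 5, 6, 9, 10, 11, 12, 13, 15, 16).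

Step 10 (ring A closure) is the most likely to fail. Palladium may transfer the enol ether to acetate (transvinylation), acetate may capture the palladated diene, or β-alkoxide elimination may open ring A before the enone is restored. The fallback sets out from 15 and uses known chemistry. Heating 15 (toluene, 110 °C, BHT) should bring about the Claisen rearrangement of the allyl vinyl ether, which forms the same C4–C4a bond and gives the 2-methylene 1,5-diketone F1 as a mixture of C4a epimers. Soft enolization of the side-chain ketone (TMSOTf, Et3N, CH2Cl2, 0 °C) should give the silyl dienol ether F2. Saegusa–Ito oxidation (Pd(OAc)2, MeCN) should then give the cross-conjugated trienone F3, a 1-oxatriene that should close by oxa-6π electrocyclization; a trace of iodine or daylight would equilibrate the C4=C4a geometry if the wrong isomer forms. The fallback returns to the route at 16.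

Step 9 (enol ether formation) comes next. Protodeboronation of 14 and oxidation of the allylic alcohol can outrun C–O bond formation, and the product may rearrange if it is warmed. The fallback sets out from 11 and builds the enol ether by alkoxyselenation and selenoxide elimination. (E)-Penta-2,4-dien-1-ol is silylated (TBSCl, imidazole) to (E)-tert-butyldimethyl(penta-2,4-dienyloxy)silane F4. Alcohol 11, F4 and N-(phenylseleno)phthalimide (CSA cat., CH2Cl2) should give the 1,2-adduct, the β-alkoxy selenide F5. Oxidation (NaIO4, NaHCO3, MeOH–H2O) gives the selenoxide F6, whose syn-elimination can only use the allylic, oxygen-bearing C3–H. The fallback returns to the route at 15.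

Step 2 (orsellinate on C7) is the third. Ligand coupling on iodine may deliver acetate instead of the hindered carboxylate, or the diketone may be oxidized further. The fallback sets out from 4 and 3 and forms the ester by acylation. Dione 4 is hydroxylated (O2, CeCl3·7H2O cat., i-PrOH) to 2-hydroxy-2-methylcyclohexane-1,3-dione F7. Acid 3 is converted (oxalyl chloride, cat. DMF, CH2Cl2) into 2,4-bis(tert-butyldimethylsilyloxy)-6-methylbenzoyl chloride F8. F7 is then acylated with F8 (DMAP, Et3N, CH2Cl2, 0 to 40 °C), kept short and cold enough to avoid α-ketol rearrangement. The fallback returns to the route at 6.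

**Further compounds**

F1 | step 10 | (1R,6R)-1-methyl-3-methylidene-2-oxo-4-[(E)-5-(tert-butyldimethylsilyloxy)-2-oxopent-3-enyl]-6-(triethylsilyloxy)cyclohexyl 2,4-bis(tert-butyldimethylsilyloxy)-6-methylbenzoate (both C4a epimers) | O=C1[C@](C)(OC(=O)c3c(C)cc(O[Si](C)(C)C(C)(C)C)cc3O[Si](C)(C)C(C)(C)C)[C@H](O[Si](CC)(CC)CC)CC(CC(=O)/C=C/CO[Si](C)(C)C(C)(C)C)C1=C
F2 | step 10 | trimethylsilyl dienol ether of F1 (C3–OSiMe3, C3=C4) | O=C1[C@](C)(OC(=O)c3c(C)cc(O[Si](C)(C)C(C)(C)C)cc3O[Si](C)(C)C(C)(C)C)[C@H](O[Si](CC)(CC)CC)CC(C=C(O[Si](C)(C)C)/C=C/CO[Si](C)(C)C(C)(C)C)C1=C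
F3 | step 10 | (1R,6R)-1-methyl-3-methylidene-2-oxo-4-[(E)-5-(tert-butyldimethylsilyloxy)-2-oxopent-3-enylidene]-6-(triethylsilyloxy)cyclohexyl 2,4-bis(tert-butyldimethylsilyloxy)-6-methylbenzoate (acyl group cis to C8a) | O=C1[C@](C)(OC(=O)c3c(C)cc(O[Si](C)(C)C(C)(C)C)cc3O[Si](C)(C)C(C)(C)C)[C@H](O[Si](CC)(CC)CC)C/C(=C/C(=O)/C=C/CO[Si](C)(C)C(C)(C)C)C1=C
F4 | step 9 | (E)-tert-butyldimethyl(penta-2,4-dienyloxy)silane | C=C/C=C/CO[Si](C)(C)C(C)(C)C
F5 | step 9 | (1R,6R)-1-methyl-2-oxo-3-({[(E)-5-(tert-butyldimethylsilyloxy)-1-(phenylselanyl)pent-3-en-2-yl]oxy}methyl)-6-(triethylsilyloxy)cyclohex-3-en-1-yl 2,4-bis(tert-butyldimethylsilyloxy)-6-methylbenzoate (both C3 epimers) | O=C1[C@](C)(OC(=O)c3c(C)cc(O[Si](C)(C)C(C)(C)C)cc3O[Si](C)(C)C(C)(C)C)[C@H](O[Si](CC)(CC)CC)CC=C1COC(C[Se]c2ccccc2)/C=C/CO[Si](C)(C)C(C)(C)C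
F6 | step 9 | selenoxide of F5 | O=C1[C@](C)(OC(=O)c3c(C)cc(O[Si](C)(C)C(C)(C)C)cc3O[Si](C)(C)C(C)(C)C)[C@H](O[Si](CC)(CC)CC)CC=C1COC(C[Se](=O)c2ccccc2)/C=C/CO[Si](C)(C)C(C)(C)C
F7 | step 2 | 2-hydroxy-2-methylcyclohexane-1,3-dione | CC1(O)C(=O)CCCC1=O
F8 | step 2 | 2,4-bis(tert-butyldimethylsilyloxy)-6-methylbenzoyl chloride | Cc1cc(O[Si](C)(C)C(C)(C)C)cc(O[Si](C)(C)C(C)(C)C)c1C(=O)Cl
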